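**Retrosynthetic overview**
- Lactone ring (C3–C3a and O1–C2 bonds): open the target to 2',3',4'-trihydroxy-6'-methoxydihydrochalcone plus phenylpyruvic acid. A one-pot hydroxyalkylation/lactonisation/dehydration closes the furanone ring last and sets the Z-benzylidene.
- Methoxy C–O bond (key step): the OMe is installed on the unmethoxylated pyrogallol ketone by dearomatisation to a hydroxy-o-quinone, conjugate addition of methanol and re-aromatisation.
- Aryl ketone: pyrogallol plus 3-phenylpropanoic acid by Friedel–Crafts acylation, which breaks the C2v symmetry of pyrogallol.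
- Ring order: the benzene ring is bought, the lactone ring is formed last, and no protecting groups are used.

Assumption: the target has no stereocentre, so "single enantiomer" is read as the single (Z)-alkene isomer of the given SMILES.

**Route**

Step 1
Reactants: 1 pyrogallol (benzene-1,2,3-triol); 2 3-phenylpropanoic acid
Product: 3 1-(2,3,4-trihydroxyphenyl)-3-phenylpropan-1-one
Conditions: BF3·OEt2 (neat, as solvent), 90 °C
Reagents that add atoms: none
Why: Nencki-type Friedel–Crafts acylation in which the BF3-activated acid attacks C4 of pyrogallol (C4 and C6 are equivalent, C5 is not activated), and the chelated ortho-hydroxy ketone formed is deactivated against a second acylation.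

Step 2
Reactants: 3 1-(2,3,4-trihydroxyphenyl)-3-phenylpropan-1-one
Product: 6 1-(2,3,4-trihydroxy-6-methoxyphenyl)-3-phenylpropan-1-one, via hydroxy-o-quinone 4 (not isolated), via methoxy-hydroxy-o-quinone 5 (not isolated)
Conditions: PhI(OAc)2 (2.2 equiv), MeOH, −20 → 0 °C, 3 added slowly; then Na2S2O4, H2O/EtOAc, rt
Reagents that add atoms: methanol (CO)
Why: Proposed new method: PhI(OAc)2 dearomatises the pyrogallol to the chelated hydroxy-o-quinone 4, whose only electrophilic ring CH (C6', β to the C4' quinone carbonyl and, in the minor tautomer, β to the aryl ketone as well) takes up methanol by 1,4-addition, the adduct re-aromatises, is re-oxidised by the second equivalent to the push–pull quinone 5 and is returned to the arene by dithionite; the closest known reactions are the oxidation of catechol in methanol to 4,5-dimethoxy-1,2-benzoquinone and the addition of nucleophiles to 3-acyl-o-quinones next to the acyl group.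

Step 3
Reactants: 6 1-(2,3,4-trihydroxy-6-methoxyphenyl)-3-phenylpropan-1-one; 7 phenylpyruvic acid (2-oxo-3-phenylpropanoic acid, 1.5 equiv)
Product: 9 target, via hydroxy lactone 8 (not isolated)
Conditions: TfOH (10 mol %), (CF3)2CHOH, 50 °C, Ar
Reagents that add atoms: none
Why: Proposed new method: acid-catalysed Friedel–Crafts hydroxyalkylation of the only free ring position (C5', ortho/para to three oxygens) by the keto group of 7, lactonisation onto the adjacent 4'-OH and E1 dehydration through a cation stabilised by the para-hydroxyl give the benzylidene lactone, and reversible protonation lets the new alkene settle as the Z isomer in which the phenyl group avoids the 4-OMe group; the closest known reaction is the phenol/glyoxylic acid or phenol/pyruvate hydroxyalkylation–lactonisation to 3-hydroxybenzofuran-2(3H)-ones.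

**Compound list**

1 | pyrogallol (benzene-1,2,3-triol) | Oc1cccc(O)c1O | starting material
2 | 3-phenylpropanoic acid (hydrocinnamic acid) | OC(=O)CCc1ccccc1 | starting material
3 | 1-(2,3,4-trihydroxyphenyl)-3-phenylpropan-1-one | O=C(CCc1ccccc1)c1ccc(O)c(O)c1O | intermediate
4 | 3-hydroxy-4-(3-phenylpropanoyl)cyclohexa-3,5-diene-1,2-dione (hydroxy-o-quinone of 3, drawn as the tautomer with the OH chelated to the ketone) | O=C(CCc1ccccc1)C1=C(O)C(=O)C(=O)C=C1 | intermediate
5 | 3-hydroxy-5-methoxy-4-(3-phenylpropanoyl)cyclohexa-3,5-diene-1,2-dione | COC1=CC(=O)C(=O)C(O)=C1C(=O)CCc1ccccc1 | intermediate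
6 | 1-(2,3,4-trihydroxy-6-methoxyphenyl)-3-phenylpropan-1-one | COc1cc(O)c(O)c(O)c1C(=O)CCc1ccccc1 | intermediate
7 | phenylpyruvic acid (2-oxo-3-phenylpropanoic acid) | OC(=O)C(=O)Cc1ccccc1 | starting material
8 | rac-3-benzyl-3,6,7-trihydroxy-4-methoxy-5-(3-phenylpropanoyl)-1-benzofuran-2(3H)-one (one uncontrolled stereocentre at C3, removed on dehydration) | COc1c(C(=O)CCc2ccccc2)c(O)c(O)c2OC(=O)C(O)(Cc3ccccc3)c12 | intermediate
9 | (3Z)-3-benzylidene-6,7-dihydroxy-4-methoxy-5-(3-phenylpropanoyl)-1-benzofuran-2(3H)-one (phenyl on the side of the lactone carbonyl) | COc1c(C(=O)CCc2ccccc2)c(O)c(O)c2c1/C(=C/c1ccccc1)C(=O)O2 | target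

**Step count and risks**

Total step count: 3. Longest linear sequence: 3.

Steps most likely to fail, most risky first:

Step 2. Methanol could add at C5' instead of C6', the hydroxy-o-quinone could couple with unoxidised pyrogallol (purpurogallin-type), or over-methoxylation could occur. The fallback sets out from 3 and comes back at 9 by closing the lactone before the dearomatisation. Ketone 3 is condensed with 7 under the step 3 conditions, through rac-3-benzyl-3,6,7-trihydroxy-5-(3-phenylpropanoyl)-1-benzofuran-2(3H)-one F2, to the 4-unsubstituted isoaurone (3E)-3-benzylidene-6,7-dihydroxy-5-(3-phenylpropanoyl)-1-benzofuran-2(3H)-one F3. F3 is a plain catechol with a single free ring position. PhI(OAc)2 in MeOH oxidises it to the o-quinone (3E)-3-benzylidene-5-(3-phenylpropanoyl)-1-benzofuran-2,6,7(3H)-trione F4, which can take up methanol only at C4 (β to both the quinone carbonyl and the ketone). Re-oxidation gives (3E)-3-benzylidene-4-methoxy-5-(3-phenylpropanoyl)-1-benzofuran-2,6,7(3H)-trione F5. Dithionite reduction gives 9 mixed with its E isomer (3E)-3-benzylidene-6,7-dihydroxy-4-methoxy-5-(3-phenylpropanoyl)-1-benzofuran-2(3H)-one F6, and catalytic I2 in CH2Cl2 in daylight equilibrates F6 to the less hindered 9.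

Step 3. Phenylpyruvic acid may self-condense or decarbonylate faster than it attacks the hindered C5' position, or the dehydration may stall. The fallback sets out from 6 and comes back at 9 by forming the C3–C3a bond first and the benzylidene afterwards. Glyoxylic acid monohydrate (MeSO3H cat., AcOH, 60 °C) gives rac-3,6,7-trihydroxy-4-methoxy-5-(3-phenylpropanoyl)-1-benzofuran-2(3H)-one F7. SnCl2·2H2O/HCl in AcOH removes the benzylic hydroxyl to give 6,7-dihydroxy-4-methoxy-5-(3-phenylpropanoyl)-1-benzofuran-2(3H)-one F8. Acid-catalysed Knoevenagel condensation of F8 with benzaldehyde (TsOH, toluene, reflux) gives 9, Z under thermodynamic control because of the 4-OMe group.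

Step 1. O-acylation, diacylation or a moderate yield with air-sensitive pyrogallol are the risks. The fallback sets out from 1 and comes back at 3 by O-acylation followed by acyl migration. 3-Phenylpropanoyl chloride/pyridine converts 1 into the tris-ester benzene-1,2,3-triyl tris(3-phenylpropanoate) F1. An AlCl3 Fries rearrangement (PhCl, 120 °C) moves one acyl group to C4, and the two unmigrated esters are hydrolysed in the work-up (aq HCl, MeOH, reflux) to give 3.

**Further compounds**

F1 | step 1 | benzene-1,2,3-triyl tris(3-phenylpropanoate) | O=C(CCc1ccccc1)Oc1cccc(OC(=O)CCc2ccccc2)c1OC(=O)CCc1ccccc1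
F2 | step 2 | rac-3-benzyl-3,6,7-trihydroxy-5-(3-phenylpropanoyl)-1-benzofuran-2(3H)-one | O=C(CCc1ccccc1)c1cc2c(OC(=O)C2(O)Cc2ccccc2)c(O)c1O
F3 | step 2 | (3E)-3-benzylidene-6,7-dihydroxy-5-(3-phenylpropanoyl)-1-benzofuran-2(3H)-one | O=C(CCc1ccccc1)c1cc2c(OC(=O)/C2=C/c2ccccc2)c(O)c1O
F4 | step 2 | (3E)-3-benzylidene-5-(3-phenylpropanoyl)-1-benzofuran-2,6,7(3H)-trione | O=C(CCc1ccccc1)C1=CC2=C(OC(=O)/C2=C/c2ccccc2)C(=O)C1=O
F5 | step 2 | (3E)-3-benzylidene-4-methoxy-5-(3-phenylpropanoyl)-1-benzofuran-2,6,7(3H)-trione | O=C(CCc1ccccc1)C1=C(OC)C2=C(OC(=O)/C2=C/c2ccccc2)C(=O)C1=O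
F6 | step 2 | (3E)-3-benzylidene-6,7-dihydroxy-4-methoxy-5-(3-phenylpropanoyl)-1-benzofuran-2(3H)-one | COc1c(C(=O)CCc2ccccc2)c(O)c(O)c2c1/C(=C\c1ccccc1)C(=O)O2
F7 | step 3 | rac-3,6,7-trihydroxy-4-methoxy-5-(3-phenylpropanoyl)-1-benzofuran-2(3H)-one | COc1c(C(=O)CCc2ccccc2)c(O)c(O)c2OC(=O)C(O)c12
F8 | step 3 | 6,7-dihydroxy-4-methoxy-5-(3-phenylpropanoyl)-1-benzofuran-2(3H)-one | COc1c(C(=O)CCc2ccccc2)c(O)c(O)c2OC(=O)Cc12
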